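**Retrosynthetic overview**
1. The target is 5,7,2',4'-tetrahydroxyflavone with a 3-hydroxy-3-methylbutyl chain on C6; the last disconnection is the pair of benzyl ethers on O5 and O7.
2. Key disconnection, ring B: its hydroxyls sit on C2' and C4' (1,3 to each other), so C2'-C3'-C4'-C5' with both oxygens is cut out as an acetoacetate-derived 1-methoxy-1,3-bis(silyloxy)diene, and C1'/C6' become a terminal alkyne on C2 of ring C (bonds C1'-C2' and C5'-C6').
3. Ring C: cyclodehydration of an ortho-hydroxyaryl ynedione (O1-C2), made by Claisen condensation (C2-C3) of an ortho-hydroxyacetophenone with ethyl 3-(trimethylsilyl)propiolate.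
4. Ring A is bought as 3,5-bis(benzyloxy)phenol. Para-formylation, Wittig reaction, hydrogenation and MeMgBr build the chain on the future C6; ortho-iodination and Stille coupling put the acetyl group on the future C4a. The single free phenol, para to the chain, fixes 6- rather than 8-substitution.
5. Ring order: A (purchased), then C, then B. The tertiary alcohol is carried free and is silylated only in the flask of the key step.

Key step: step 12

Remark: the target has no stereocentre; the silyl enol ether and the diene made from methyl acetoacetate are used as double-bond isomer mixtures, because this geometry vanishes on aromatization.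

**Route**

Step 1
Reactants: 1 3,5-bis(benzyloxy)phenol
Product: 3 2,6-bis(benzyloxy)-4-hydroxybenzaldehyde, via aryl iminium chloride 2 (not isolated)
Conditions: POCl3, DMF, MeCN, 0 °C to rt; then H2O, 50 °C
Reagents that add atoms: N,N-dimethylformamide CN(C)C=O; water O
Why: Vilsmeier-Haack formylation, in which the chloroiminium ion should attack mainly the carbon para to the free hydroxyl (between the two benzyloxy groups), as is usual for 3,5-dialkoxyphenols, the hydrogen-bonded ortho isomer being removed by chromatography and the benzyl ethers being inert to the reagent.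

Step 2
Reactants: 3 2,6-bis(benzyloxy)-4-hydroxybenzaldehyde; 4 1-(triphenylphosphoranylidene)propan-2-one
Product: 5 (E)-4-[2,6-bis(benzyloxy)-4-hydroxyphenyl]but-3-en-2-one
Conditions: toluene, 110 °C
Reagents that add atoms: none
Why: Wittig olefination with a stabilized keto ylide, which should give the (E)-enone and tolerates the free phenol.

Step 3
Reactants: 5 (E)-4-[2,6-bis(benzyloxy)-4-hydroxyphenyl]but-3-en-2-one
Product: 6 4-[2,6-bis(benzyloxy)-4-hydroxyphenyl]butan-2-one
Conditions: H2 (4 atm), RhCl(PPh3)3 (5 mol %), toluene/EtOH, 50 °C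
Reagents that add atoms: none
Why: Homogeneous hydrogenation with RhCl(PPh3)3 should saturate the disubstituted enone C=C bond without hydrogenolysis of the aryl benzyl ethers or reduction of the ketone, which a heterogeneous palladium catalyst would not guarantee.

Step 4
Reactants: 6 4-[2,6-bis(benzyloxy)-4-hydroxyphenyl]butan-2-one
Product: 7 3,5-bis(benzyloxy)-4-(3-hydroxy-3-methylbutyl)phenol
Conditions: MeMgBr (3 equiv), THF, 0 °C to rt; aq. NH4Cl
Reagents that add atoms: methylmagnesium bromide C[Mg]Br
Why: Grignard addition to the unhindered methyl ketone after the first equivalent has deprotonated the phenol, no other electrophile being present.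

Step 5
Reactants: 7 3,5-bis(benzyloxy)-4-(3-hydroxy-3-methylbutyl)phenol
Product: 8 3,5-bis(benzyloxy)-4-(3-hydroxy-3-methylbutyl)-2-iodophenol
Conditions: N-iodosuccinimide (1.0 equiv), CH2Cl2, -20 °C to 0 °C, dark
Reagents that add atoms: N-iodosuccinimide O=C1CCC(=O)N1I
Why: Electrophilic aromatic iodination of a highly activated phenol whose para position is blocked and whose two ortho positions are equivalent, so that one equivalent of reagent should give a single mono-iodide.

Step 6
Reactants: 8 3,5-bis(benzyloxy)-4-(3-hydroxy-3-methylbutyl)-2-iodophenol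
Product: 10 1-[2,4-bis(benzyloxy)-6-hydroxy-3-(3-hydroxy-3-methylbutyl)phenyl]ethan-1-one, via 1-ethoxyvinyl arene 9 (not isolated)
Conditions: tributyl(1-ethoxyvinyl)stannane, Pd(PPh3)4 (5 mol %), toluene, 100 °C; then 1 M HCl, THF, rt
Reagents that add atoms: tributyl(1-ethoxyvinyl)stannane CCCC[Sn](CCCC)(CCCC)C(=C)OCC; water O
Why: Stille coupling with an acetyl-anion equivalent followed by mild hydrolysis of the enol ether should install the ortho-acetyl group without the Lewis acids of a Friedel-Crafts or Fries acylation, which would ionize the tertiary alcohol and attack the benzyl ethers.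

Step 7
Reactants: 10 1-[2,4-bis(benzyloxy)-6-hydroxy-3-(3-hydroxy-3-methylbutyl)phenyl]ethan-1-one; 11 ethyl 3-(trimethylsilyl)propiolate
Product: 12 1-[2,4-bis(benzyloxy)-6-hydroxy-3-(3-hydroxy-3-methylbutyl)phenyl]-5-(trimethylsilyl)pent-4-yne-1,3-dione
Conditions: LiN(SiMe3)2 (4.5 equiv), THF, -78 °C; then 11, -78 °C to -30 °C; AcOH
Reagents that add atoms: none
Why: Crossed Claisen condensation in which the lithium enolate of the methyl ketone (phenol and alcohol also deprotonated) attacks the ester carbonyl of the non-enolizable ynoate, the silyl group shielding the alkyne terminus from conjugate attack and the product being held as its unreactive diketonate until the quench.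

Step 8
Reactants: 12 1-[2,4-bis(benzyloxy)-6-hydroxy-3-(3-hydroxy-3-methylbutyl)phenyl]-5-(trimethylsilyl)pent-4-yne-1,3-dione
Product: 13 5,7-bis(benzyloxy)-6-(3-hydroxy-3-methylbutyl)-2-[(trimethylsilyl)ethynyl]chromen-4-one
Conditions: p-TsOH (10 mol %), CH2Cl2, rt
Reagents that add atoms: none
Why: Acid-catalysed cyclodehydration of an ortho-hydroxyaryl 1,3-diketone (the closing stage of a Baker-Venkataraman-type chromone synthesis), the phenol adding 6-exo-trig to the ynone carbonyl and the hemiketal losing water under conditions mild enough for the tertiary alcohol, the benzyl ethers and the alkynylsilane.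

Step 9
Reactants: 13 5,7-bis(benzyloxy)-6-(3-hydroxy-3-methylbutyl)-2-[(trimethylsilyl)ethynyl]chromen-4-one
Product: 14 5,7-bis(benzyloxy)-2-ethynyl-6-(3-hydroxy-3-methylbutyl)chromen-4-one
Conditions: Bu4NF, AcOH, THF, -20 °C to 0 °C
Reagents that add atoms: none
Why: Fluoride-induced protodesilylation of an alkynylsilane, buffered with acetic acid so that the acetylide is protonated at once and no basic species can add to the electrophilic enynone.

Step 10
Reactants: 15 methyl acetoacetate
Product: 16 methyl 3-(trimethylsilyloxy)but-2-enoate (E/Z mixture)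
Conditions: Me3SiCl, Et3N, hexane, rt
Reagents that add atoms: chlorotrimethylsilane C[Si](C)(C)Cl
Why: O-silylation of the enol of a β-keto ester under soft enolization (silyl enol ether formation), the isomer mixture being acceptable because the geometry is lost in the next step.

Step 11
Reactants: 16 methyl 3-(trimethylsilyloxy)but-2-enoate
Product: 17 1-methoxy-1,3-bis(trimethylsilyloxy)buta-1,3-diene
Conditions: LiN(iPr)2, THF, -78 °C; then Me3SiCl, -78 °C to rt; distillation
Reagents that add atoms: chlorotrimethylsilane C[Si](C)(C)Cl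
Why: Kinetic γ-deprotonation of the silyloxycrotonate to the extended dienolate and O-silylation at the ester oxygen should give the bis(silyloxy)diene, a standard two-step preparation from acetoacetates.

Step 12
Reactants: 14 5,7-bis(benzyloxy)-2-ethynyl-6-(3-hydroxy-3-methylbutyl)chromen-4-one; 17 1-methoxy-1,3-bis(trimethylsilyloxy)buta-1,3-diene
Product: 20 5,7-bis(benzyloxy)-2-(2,4-dihydroxyphenyl)-6-(3-hydroxy-3-methylbutyl)chromen-4-one, via trimethylsilyl ether 18 (not isolated), via cyclohexadiene cycloadduct 19 (not isolated)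
Conditions: N,O-bis(trimethylsilyl)acetamide (1.5 equiv), toluene, 60 °C; then 17 (3 equiv), 100 °C, sealed tube; then 1 M HCl, THF, rt
Reagents that add atoms: none
Why: Proposed new method: a 2-ethynylchromone has not been shown as dienophile for a 1-alkoxy-1,3-bis(silyloxy)diene, but its alkyne is a vinylogous ynone (activated by the C4 carbonyl through C3=C2), so a concerted, strongly asynchronous [4+2] cycloaddition is expected in which the nucleophilic CH2 terminus of 17 bonds to the terminal alkyne carbon (future C6') and the ketene-acetal carbon to the internal one (C1'). The closest known reaction type is the Diels-Alder addition and aromatization of 1-alkoxy-1,3-bis(silyloxy)dienes with acetylenic ketones and esters, which gives resorcinols. Ring B closes as a six-membered carbocycle in the cycloaddition itself (bonds C1'-C2' and C5'-C6'), giving cyclohexa-1,4-diene 19, whose acetal carbon is a transient racemic centre, so that no stereocentre has to be controlled. Dilute acid then expels methanol from the mixed acetal, the ring aromatizes, and the two aryl and one tertiary-alkyl trimethylsilyl ethers are hydrolysed in the same work-up. The step needs regioselectivity (oxygens on C2' and C4', not on C3' and C5'), secured by the match of the large HOMO coefficient at the diene CH2 with the large LUMO coefficient at the terminal alkyne carbon, and chemoselectivity for the alkyne, secured by the absence of a Lewis acid (no addition at C2 or C4 of the chromone) and by the trisubstituted, O1-donor-substituted nature of C2=C3. The tertiary alcohol is silylated in the same flask beforehand (18) so that it cannot protonate the diene.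

Step 13
Reactants: 20 5,7-bis(benzyloxy)-2-(2,4-dihydroxyphenyl)-6-(3-hydroxy-3-methylbutyl)chromen-4-one
Product: 21 2-(2,4-dihydroxyphenyl)-5,7-dihydroxy-6-(3-hydroxy-3-methylbutyl)chromen-4-one
Conditions: H2 (1 atm), Pd/C (10 wt %), EtOAc/MeOH, rt
Reagents that add atoms: none
Why: Hydrogenolysis of the two aryl benzyl ethers over Pd/C, under which the aryl-conjugated chromone C2=C3 bond and the tertiary alcohol should stay intact if the uptake is stopped after two equivalents of hydrogen.

**Compound list**
1 | 3,5-bis(benzyloxy)phenol | Oc1cc(OCc2ccccc2)cc(OCc2ccccc2)c1 | starting material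
2 | N-{[2,6-bis(benzyloxy)-4-hydroxyphenyl]methylidene}-N-methylmethanaminium chloride | C[N+](C)=Cc1c(OCc2ccccc2)cc(O)cc1OCc1ccccc1.[Cl-] | intermediate
3 | 2,6-bis(benzyloxy)-4-hydroxybenzaldehyde | O=Cc1c(OCc2ccccc2)cc(O)cc1OCc1ccccc1 | intermediate
4 | 1-(triphenylphosphoranylidene)propan-2-one | CC(=O)C=P(c1ccccc1)(c1ccccc1)c1ccccc1 | starting material
5 | (E)-4-[2,6-bis(benzyloxy)-4-hydroxyphenyl]but-3-en-2-one | CC(=O)/C=C/c1c(OCc2ccccc2)cc(O)cc1OCc1ccccc1 | intermediate
6 | 4-[2,6-bis(benzyloxy)-4-hydroxyphenyl]butan-2-one | CC(=O)CCc1c(OCc2ccccc2)cc(O)cc1OCc1ccccc1 | intermediate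
7 | 3,5-bis(benzyloxy)-4-(3-hydroxy-3-methylbutyl)phenol | CC(C)(O)CCc1c(OCc2ccccc2)cc(O)cc1OCc1ccccc1 | intermediate
8 | 3,5-bis(benzyloxy)-4-(3-hydroxy-3-methylbutyl)-2-iodophenol | CC(C)(O)CCc1c(OCc2ccccc2)cc(O)c(I)c1OCc1ccccc1 | intermediate
9 | 3,5-bis(benzyloxy)-2-(1-ethoxyethenyl)-4-(3-hydroxy-3-methylbutyl)phenol | CCOC(=C)c1c(O)cc(OCc2ccccc2)c(CCC(C)(C)O)c1OCc1ccccc1 | intermediate
10 | 1-[2,4-bis(benzyloxy)-6-hydroxy-3-(3-hydroxy-3-methylbutyl)phenyl]ethan-1-one | CC(=O)c1c(O)cc(OCc2ccccc2)c(CCC(C)(C)O)c1OCc1ccccc1 | intermediate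
11 | ethyl 3-(trimethylsilyl)propiolate | CCOC(=O)C#C[Si](C)(C)C | starting material
12 | 1-[2,4-bis(benzyloxy)-6-hydroxy-3-(3-hydroxy-3-methylbutyl)phenyl]-5-(trimethylsilyl)pent-4-yne-1,3-dione | C[Si](C)(C)C#CC(=O)CC(=O)c1c(O)cc(OCc2ccccc2)c(CCC(C)(C)O)c1OCc1ccccc1 | intermediate
13 | 5,7-bis(benzyloxy)-6-(3-hydroxy-3-methylbutyl)-2-[(trimethylsilyl)ethynyl]chromen-4-one | CC(C)(O)CCc1c(OCc2ccccc2)cc2oc(C#C[Si](C)(C)C)cc(=O)c2c1OCc1ccccc1 | intermediate
14 | 5,7-bis(benzyloxy)-2-ethynyl-6-(3-hydroxy-3-methylbutyl)chromen-4-one | CC(C)(O)CCc1c(OCc2ccccc2)cc2oc(C#C)cc(=O)c2c1OCc1ccccc1 | intermediate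
15 | methyl acetoacetate | COC(=O)CC(C)=O | starting material
16 | methyl 3-(trimethylsilyloxy)but-2-enoate (E/Z mixture) | COC(=O)C=C(C)O[Si](C)(C)C | intermediate
17 | 1-methoxy-1,3-bis(trimethylsilyloxy)buta-1,3-diene (C1=C2 geometry not defined) | COC(O[Si](C)(C)C)=CC(=C)O[Si](C)(C)C | intermediate
18 | 5,7-bis(benzyloxy)-2-ethynyl-6-[3-methyl-3-(trimethylsilyloxy)butyl]chromen-4-one | CC(C)(O[Si](C)(C)C)CCc1c(OCc2ccccc2)cc2oc(C#C)cc(=O)c2c1OCc1ccccc1 | intermediate
19 | 5,7-bis(benzyloxy)-2-[6-methoxy-4,6-bis(trimethylsilyloxy)cyclohexa-1,4-dien-1-yl]-6-[3-methyl-3-(trimethylsilyloxy)butyl]chromen-4-one (racemic at the acetal carbon) | CC(C)(O[Si](C)(C)C)CCc1c(OCc2ccccc2)cc2oc(C3=CCC(O[Si](C)(C)C)=CC3(OC)O[Si](C)(C)C)cc(=O)c2c1OCc1ccccc1 | intermediate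
20 | 5,7-bis(benzyloxy)-2-(2,4-dihydroxyphenyl)-6-(3-hydroxy-3-methylbutyl)chromen-4-one | CC(C)(O)CCc1c(OCc2ccccc2)cc2oc(-c3ccc(O)cc3O)cc(=O)c2c1OCc1ccccc1 | intermediate
21 | 2-(2,4-dihydroxyphenyl)-5,7-dihydroxy-6-(3-hydroxy-3-methylbutyl)chromen-4-one | CC(C)(O)CCc1c(O)cc2oc(-c3ccc(O)cc3O)cc(=O)c2c1O | target

**Step count**
Total step count: 13. Longest linear sequence: 11 steps (steps 1 to 9, 12 and 13); steps 10 and 11 make the diene.

**Steps most likely to fail**

Step 12 (carries the label). The vinylogous ynone is further deactivated by the two alkoxy donors of ring A, so cycloaddition may be slower than thermal or hydrolytic loss of the diene. Alternatively, the first C-C bond may form without ring closure (vinylogous Mukaiyama-Michael addition with silyl transfer), leaving an open-chain keto ester that cannot aromatize. The fallback uses known chemistry and brings ring B in ready-made by the classical flavone synthesis. It sets out from 10: Claisen condensation with methyl 2,4-bis(benzyloxy)benzoate (NaH, THF, reflux) should give the diaryl 1,3-diketone F1. Cyclodehydration with catalytic p-TsOH should give the tetrabenzyl flavone F2. Hydrogenolysis under the conditions of step 13 removes all four benzyl groups and comes back to the route at 21.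

Step 7. The enolate or the lithium ethoxide set free may add to the ynoate in conjugate fashion instead of at the carbonyl, or the base may strip the silyl group from the alkyne, after which the terminal ynone oligomerizes. The fallback delivers the acyl group intramolecularly (Baker-Venkataraman rearrangement), where attack at the carbonyl through a six-membered transition state is the only option. It sets out from 10: esterification of the phenol with 3-(trimethylsilyl)propiolic acid (N,N'-dicyclohexylcarbodiimide, CH2Cl2, 0 °C; the hindered tertiary alcohol should not be acylated) gives the aryl propiolate F3. Treatment with LiN(SiMe3)2 in THF at -78 °C then shifts the acyl group from oxygen to the enolate carbon and comes back to the route at 12.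

Step 8. Instead of the phenol closing onto the carbonyl, the enol oxygen of the diketone may add to the alkyne (6-endo-dig) and give a 4-pyranone, or the acid may dehydrate the tertiary alcohol before ring closure is complete. The fallback closes ring C on a diketone that holds no alkyne and makes the alkyne afterwards by one-carbon homologation. It sets out from 10: Claisen condensation with ethyl diethoxyacetate (LiN(SiMe3)2, THF) should give the diethoxy diketone F4. Aqueous HCl in THF closes the chromone and hydrolyses the acetal to the chromone-2-carbaldehyde F5. Seyferth-Gilbert homologation with dimethyl (1-diazo-2-oxopropyl)phosphonate (Ohira-Bestmann reagent; K2CO3, MeOH, 0 °C) comes back to the route at 14, bypassing 12 and 13.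

Further compounds
F1 | step 12 | 1-[2,4-bis(benzyloxy)-6-hydroxy-3-(3-hydroxy-3-methylbutyl)phenyl]-3-[2,4-bis(benzyloxy)phenyl]propane-1,3-dione | O=C(CC(=O)c1c(O)cc(OCc2ccccc2)c(CCC(C)(C)O)c1OCc1ccccc1)c1ccc(OCc2ccccc2)cc1OCc1ccccc1
F2 | step 12 | 5,7-bis(benzyloxy)-2-[2,4-bis(benzyloxy)phenyl]-6-(3-hydroxy-3-methylbutyl)chromen-4-one | CC(C)(O)CCc1c(OCc2ccccc2)cc2oc(-c3ccc(OCc4ccccc4)cc3OCc3ccccc3)cc(=O)c2c1OCc1ccccc1
F3 | step 7 | 2-acetyl-3,5-bis(benzyloxy)-4-(3-hydroxy-3-methylbutyl)phenyl 3-(trimethylsilyl)prop-2-ynoate | CC(=O)c1c(OC(=O)C#C[Si](C)(C)C)cc(OCc2ccccc2)c(CCC(C)(C)O)c1OCc1ccccc1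
F4 | step 8 | 1-[2,4-bis(benzyloxy)-6-hydroxy-3-(3-hydroxy-3-methylbutyl)phenyl]-4,4-diethoxybutane-1,3-dione | CCOC(OCC)C(=O)CC(=O)c1c(O)cc(OCc2ccccc2)c(CCC(C)(C)O)c1OCc1ccccc1
F5 | step 8 | 5,7-bis(benzyloxy)-6-(3-hydroxy-3-methylbutyl)-4-oxo-4H-chromene-2-carbaldehyde | CC(C)(O)CCc1c(OCc2ccccc2)cc2oc(C=O)cc(=O)c2c1OCc1ccccc1
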